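**Retrosynthetic overview**
1. The three esters go on last: target 32 comes from triol 27 (longipin-2-en-1-one 7,8,9-triol) by acetylation of the least hindered C8–OH, then angeloylation of both C7–OH and C9–OH.
2. The cyclohexenone ring (C1–C2=C3–C4–C5–C11) is closed last, by the C1–C11 bond: a cyclobutyl radical at C11 adds 6-exo to the formyl carbon C1 of a (Z)-enal arm on C4, and oxidation gives the enone.
3. Enabling feature: C4 and C11 are cis-1,3 across the cyclobutane C4–C5–C11–C10 of a bicyclo[4.1.1]octane, and the Z C2=C3 bond holds C1 over C11. C11 arrives as a cyclobutanone carbon, so a radical can be made there whatever its configuration.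
4. The cycloheptane (C5–C6–C7–C8–C9–C10–C11) and the cyclobutane form together by an intramolecular ketene–diene [2+2] (bonds C11–C10 and C5–C4) of acyclic acid 17.
5. Acid 17 comes from D-erythronolactone acetonide (C8, C9), Ohira–Bestmann homologation (C10≡C4), reverse prenylation (C7, C6, C5, C11), and carboalumination/coupling with a (Z)-3-iodobutenyl ether (C3, C2, C1).

Key step: step 16

Remark: atom numbers C1–C11 are those of the longipinane skeleton (C1 carbonyl, C2=C3, C6 gem-dimethyl, C7–C9 oxygenated, C10 quaternary methyl carbon, C11 bridgehead next to C1). Compounds 1, 5 and 29 are taken as commercial, and (−)-Ipc2B-prenyl is prepared beforehand from (−)-Ipc2BH and 3-methylbuta-1,2-diene.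

**Step 1**
Reactants: 1 but-2-yn-1-ol
Product: 3 (Z)-3-iodobut-2-en-1-ol, via cyclic alkenylalanate 2 (not isolated)
Conditions: Red-Al, Et2O/THF, 0 °C → rt; then I2, −78 → 0 °C; aq. Rochelle salt/Na2S2O3
Reagents that add atoms: iodine, II
Why: alkoxide-directed trans-hydroalumination of the propargylic alcohol places Al on C3 cis to the CH2O group, and iodinolysis with retention should give the Z-iodide (hydroalumination–iodination).

**Step 2**
Reactants: 3 (Z)-3-iodobut-2-en-1-ol
Product: 4 (Z)-tert-butyl[(3-iodobut-2-en-1-yl)oxy]dimethylsilane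
Conditions: TBSCl, imidazole, CH2Cl2, 0 °C → rt
Reagents that add atoms: tert-butyldimethylsilyl chloride, CC(C)(C)[Si](C)(C)Cl
Why: standard silylation of a primary alcohol; no stereocentre is touched.

**Step 3**
Reactants: 5 2,3-O-isopropylidene-D-erythronolactone
Product: 6 2,3-O-isopropylidene-D-erythrose (lactol)
Conditions: DIBAL-H, CH2Cl2, −78 °C; Rochelle salt
Reagents that add atoms: none
Why: partial reduction of a γ-lactone stops at the lactol at low temperature; C8 and C9 come from the chiral pool.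

**Step 4**
Reactants: 6 2,3-O-isopropylidene-D-erythrose
Product: 7 [(4R,5S)-5-ethynyl-2,2-dimethyl-1,3-dioxolan-4-yl]methanol
Conditions: Ohira–Bestmann reagent, K2CO3, MeOH, 0 °C → rt
Reagents that add atoms: dimethyl (1-diazo-2-oxopropyl)phosphonate, COP(=O)(OC)C(=[N+]=[N-])C(C)=O
Why: Seyferth–Gilbert homologation (Ohira–Bestmann variant) of the open aldehyde form of the lactol should give the terminal alkyne C10≡C4 and free the C7 hydroxyl, with C9 kept under the mild base.

**Step 5**
Reactants: 7 alkynyl alcohol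
Product: 8 (4S,5S)-5-ethynyl-2,2-dimethyl-1,3-dioxolane-4-carbaldehyde
Conditions: Dess–Martin periodinane, NaHCO3, CH2Cl2, 0 °C; used crude
Reagents that add atoms: none
Why: buffered Dess–Martin oxidation gives the α-alkoxy aldehyde without base, so the cis-dioxolane should not epimerise.

**Step 6**
Reactants: 8 aldehyde
Product: 10 (1S)-1-[(4R,5S)-5-ethynyl-2,2-dimethyl-1,3-dioxolan-4-yl]-2,2-dimethylbut-3-en-1-ol, via borinate 9 (not isolated)
Conditions: (−)-Ipc2B-prenyl [from (+)-α-pinene], Et2O, −78 °C → rt; then NaOH, H2O2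
Reagents that add atoms: (−)-B-(3-methylbut-2-enyl)diisopinocampheylborane, CC(C)=CCB([C@@H]1C[C@@H]2C[C@H]([C@H]1C)C2(C)C)[C@@H]1C[C@@H]2C[C@H]([C@H]1C)C2(C)C
Why: reverse prenylation by asymmetric allylboration through a chair transition state forms C7–C6 at the tertiary carbon; the (+)-α-pinene-derived reagent attacks the Si face and should set 7S by reagent control against the Felkin preference of the aldehyde.

**Step 7**
Reactants: 10 homoallylic alcohol
Product: 11 TBS ether of 10
Conditions: TBSOTf, 2,6-lutidine, CH2Cl2, −78 → 0 °C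
Reagents that add atoms: tert-butyldimethylsilyl triflate, CC(C)(C)[Si](C)(C)OS(=O)(=O)C(F)(F)F
Why: the silyl triflate silylates the hindered neopentyl-type carbinol, which would otherwise lactonise onto C11 later.

**Step 8**
Reactants: 11 TBS ether of 10; 4 (Z)-vinyl iodide
Product: 13 (2Z,4E)-dienyl bis-silyl ether, via alkenylalane 12 (not isolated)
Conditions: Me3Al, Cp2ZrCl2, CH2Cl2, 0 °C → rt; then 4, Pd(PPh3)4 (5 mol %), ZnCl2 (cat.), THF, rt
Reagents that add atoms: trimethylaluminium, C[Al](C)C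
Why: Zr-catalysed syn-carboalumination puts the methyl group on C10 and Al on C4, and the Negishi alkenyl–alkenyl coupling proceeds with retention on both partners, so C10=C4 should be E and C3=C2 Z; the monosubstituted alkene does not react.

**Step 9**
Reactants: 13 dienyl bis-silyl ether
Product: 15 primary alcohol (C11–OH), via B-alkyl-9-BBN 14 (not isolated)
Conditions: 9-BBN, THF, 0 °C → rt; then NaOH, H2O2, 0 °C
Reagents that add atoms: hydrogen peroxide, OO
Why: 9-BBN hydroborates the monosubstituted vinyl group anti-Markovnikov and should leave the two trisubstituted diene bonds alone.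

**Step 10**
Reactants: 15 primary alcohol
Product: 17 carboxylic acid, via aldehyde 16 (not isolated)
Conditions: TEMPO (cat.), PhI(OAc)2, MeCN/pH 7 buffer, rt
Reagents that add atoms: water, O
Why: oxoammonium oxidation takes the primary alcohol through the aldehyde hydrate to the acid and tolerates silyl ethers, acetonide and diene.

**Step 11**
Reactants: 17 carboxylic acid
Product: 20 bicyclo[4.1.1]octan-8-one, via acid chloride 18 (not isolated), via ketene 19 (not isolated)
Conditions: 1-chloro-N,N,2-trimethylprop-1-en-1-amine, CH2Cl2, 0 °C; then slow addition to Et3N, toluene, 110 °C, high dilution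
Reagents that add atoms: none
Why: intramolecular ketene–1,3-diene [2+2] cycloaddition: as in ketene–diene additions the carbonyl carbon C11 bonds to the diene terminus C10 and C5 to the allylic carbon C4, which with the four-atom tether gives the bridged cycloheptane-cyclobutanone; the E geometry of C10=C4 is retained, so the C3 arm ends trans to C9, and the cis-dioxolane is expected to keep O9 gauche rather than anti to the forming C11–C10 bond, putting the carbonyl bridge on the side of O8/O9.

**Step 12**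
Reactants: 20 bicyclo[4.1.1]octan-8-one
Product: 21 cyclobutanol
Conditions: NaBH4, MeOH, 0 °C
Reagents that add atoms: none
Why: hydride reduction of the strained ketone; the configuration at C11 is erased in step 16, so either epimer serves.

**Step 13**
Reactants: 21 cyclobutanol
Product: 22 S-methyl xanthate
Conditions: NaH, imidazole (cat.), CS2, THF, 0 °C → rt; then MeI
Reagents that add atoms: carbon disulfide, S=C=S; iodomethane, CI
Why: standard xanthate formation; Chugaev elimination is not available because it would need a bridgehead cyclobutene.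

**Step 14**
Reactants: 22 xanthate
Product: 23 allylic alcohol
Conditions: HF·pyridine, pyridine, THF, 0 °C
Reagents that add atoms: none
Why: the primary allylic silyl ether is cleaved much faster than the hindered secondary one at C7.

**Step 15**
Reactants: 23 allylic alcohol
Product: 24 (Z)-enal xanthate
Conditions: MnO2, CH2Cl2, rt
Reagents that add atoms: none
Why: MnO2 oxidises the allylic alcohol under neutral conditions, so the Z geometry of C2=C3 should be kept.

**Step 16**
Reactants: 24 (Z)-enal xanthate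
Product: 25 tricyclic allylic alcohol (C1 epimers)
Conditions: Bu3SnH and AIBN by syringe pump, benzene (0.005 M), 80 °C
Reagents that add atoms: none
Why: Tributyltin radical attacks the thiocarbonyl sulfur of the xanthate and the adduct fragments to the C11 cyclobutyl radical (Barton–McCombie radical generation); this radical adds to the formyl carbon C1 of the (Z)-enal arm and the resulting allylic alkoxy radical is quenched by Bu3SnH, which carries the chain. The closest known reaction type is the 6-exo cyclisation of alkyl radicals onto aldehyde carbonyl groups. The cyclohexene ring C1–C2=C3–C4–C5–C11 closes in the 6-exo-trig mode on the C=O bond and creates the bicyclo[3.1.1]heptene. C11 becomes stereogenic: C1 can reach it only on the cyclobutane face that carries the C4 arm (cis-1,3 across the ring, anti to the C6–C9 bridge), so C11–H ends on the side of that bridge as in the target whatever the configuration of the xanthate, and the new carbinol centre C1 forms as a mixture that step 17 removes. The step needs ring closure to beat reduction of the cyclobutyl radical and attack of tin radicals on the enal; slow addition of Bu3SnH at high dilution, the much faster reaction of tin radicals with C=S, and the Z C2=C3 bond on the rigid bicyclo[4.1.1]octane, which holds C1 directly above C11, should secure this. Conjugate addition is excluded because C3 cannot be reached from C11 without forming a bicyclo[1.1.1]pentane.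

**Step 17**
Reactants: 25 tricyclic allylic alcohol
Product: 26 7-O-TBS-8,9-O-isopropylidene-longipin-2-en-1-one
Conditions: Dess–Martin periodinane, NaHCO3, CH2Cl2, rt
Reagents that add atoms: none
Why: oxidation of both C1 epimers converges on the conjugated enone.

**Step 18**
Reactants: 26 protected enone
Product: 27 (4R,5S,7S,8R,9S,10R,11R)-7,8,9-trihydroxylongipin-2-en-1-one
Conditions: aq. HF (48%), MeCN, 0 °C → rt
Reagents that add atoms: none
Why: aqueous HF should cleave the silyl ether and hydrolyse the acetonide in one operation without the strong acid that rearranges longipinanes.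

**Step 19**
Reactants: 27 triol
Product: 28 8-O-acetyl triol
Conditions: Ac2O (1.05 equiv), 2,4,6-collidine, CH2Cl2, −40 → 0 °C
Reagents that add atoms: acetic anhydride, CC(=O)OC(C)=O
Why: C8–OH is flanked by two CH(OH) carbons, whereas C7–OH and C9–OH are neopentyl-type (next to C6 and C10), so the first acylation should go to O8.

**Step 20**
Reactants: 28 8-O-acetyl triol; 29 angelic acid
Product: 32 target, via mixed anhydride 30 (not isolated), via 7-O-angeloyl mono-ester 31 (not isolated)
Conditions: 29 (5 equiv), 2,4,6-trichlorobenzoyl chloride (5 equiv), Et3N, toluene, rt; then 28, 80 °C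
Reagents that add atoms: angelic acid (second equivalent, for the second hydroxyl), C/C=C(/C)C(=O)O
Why: Yamaguchi-type esterification, in which two molecules of the angelic trichlorobenzoic anhydride acylate the hindered C7 and C9 hydroxyls one after the other (the order does not matter, since the 9-O-mono-ester converges on the same diester) without base-induced isomerisation of the Z acid to the tiglate.

**Compound list**
1 | but-2-yn-1-ol | CC#CCO | starting material
2 | sodium cyclic (Z)-alkenylalanate of 1 | [Na+].COCCO[Al-]1(OCCOC)OCC=C1C | intermediate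
3 | (Z)-3-iodobut-2-en-1-ol | C/C(I)=C/CO | intermediate
4 | (Z)-tert-butyl[(3-iodobut-2-en-1-yl)oxy]dimethylsilane | C/C(I)=C/CO[Si](C)(C)C(C)(C)C | intermediate
5 | 2,3-O-isopropylidene-D-erythronolactone | O=C1OC[C@H]2OC(C)(C)O[C@@H]12 | starting material
6 | 2,3-O-isopropylidene-D-erythrose (lactol, anomers) | OC1OC[C@H]2OC(C)(C)O[C@@H]12 | intermediate
7 | [(4R,5S)-5-ethynyl-2,2-dimethyl-1,3-dioxolan-4-yl]methanol | C#C[C@@H]1OC(C)(C)O[C@@H]1CO | intermediate
8 | (4S,5S)-5-ethynyl-2,2-dimethyl-1,3-dioxolane-4-carbaldehyde | C#C[C@@H]1OC(C)(C)O[C@@H]1C=O | intermediate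
9 | diisopinocampheylborinate of 10 | C#C[C@@H]1OC(C)(C)O[C@@H]1[C@@H](OB([C@@H]2C[C@@H]3C[C@H]([C@H]2C)C3(C)C)[C@@H]2C[C@@H]3C[C@H]([C@H]2C)C3(C)C)C(C)(C)C=C | intermediate
10 | (1S)-1-[(4R,5S)-5-ethynyl-2,2-dimethyl-1,3-dioxolan-4-yl]-2,2-dimethylbut-3-en-1-ol | C#C[C@@H]1OC(C)(C)O[C@@H]1[C@@H](O)C(C)(C)C=C | intermediate
11 | TBS ether of 10 (C7–OTBS) | C#C[C@@H]1OC(C)(C)O[C@@H]1[C@@H](O[Si](C)(C)C(C)(C)C)C(C)(C)C=C | intermediate
12 | (E)-alkenyl(dimethyl)alane from 11 (Me on C10, Al on C4) | C=CC(C)(C)[C@H](O[Si](C)(C)C(C)(C)C)[C@H]1OC(C)(C)O[C@H]1/C(C)=C/[Al](C)C | intermediate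
13 | triene: C5=C11 vinyl, (E)-C10=C4, (Z)-C3=C2; 7-OTBS, 8,9-acetonide, 1-OTBS | C=CC(C)(C)[C@H](O[Si](C)(C)C(C)(C)C)[C@H]1OC(C)(C)O[C@H]1/C(C)=C/C(C)=C\CO[Si](C)(C)C(C)(C)C | intermediate
14 | B-alkyl-9-borabicyclo[3.3.1]nonane from 13 (B on C11) | C1CCC2CCCC1B2CCC(C)(C)[C@H](O[Si](C)(C)C(C)(C)C)[C@H]1OC(C)(C)O[C@H]1/C(C)=C/C(C)=C\CO[Si](C)(C)C(C)(C)C | intermediate
15 | primary alcohol (C11–OH) | OCCC(C)(C)[C@H](O[Si](C)(C)C(C)(C)C)[C@H]1OC(C)(C)O[C@H]1/C(C)=C/C(C)=C\CO[Si](C)(C)C(C)(C)C | intermediate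
16 | aldehyde (C11 formyl) | O=CCC(C)(C)[C@H](O[Si](C)(C)C(C)(C)C)[C@H]1OC(C)(C)O[C@H]1/C(C)=C/C(C)=C\CO[Si](C)(C)C(C)(C)C | intermediate
17 | carboxylic acid (C11 carboxyl, C5 methylene, C6 gem-dimethyl, diene arm) | OC(=O)CC(C)(C)[C@H](O[Si](C)(C)C(C)(C)C)[C@H]1OC(C)(C)O[C@H]1/C(C)=C/C(C)=C\CO[Si](C)(C)C(C)(C)C | intermediate
18 | acid chloride of 17 | ClC(=O)CC(C)(C)[C@H](O[Si](C)(C)C(C)(C)C)[C@H]1OC(C)(C)O[C@H]1/C(C)=C/C(C)=C\CO[Si](C)(C)C(C)(C)C | intermediate
19 | ketene (O=C11=C5) | O=C=CC(C)(C)[C@H](O[Si](C)(C)C(C)(C)C)[C@H]1OC(C)(C)O[C@H]1/C(C)=C/C(C)=C\CO[Si](C)(C)C(C)(C)C | intermediate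
20 | bicyclo[4.1.1]octan-8-one: C11 carbonyl bridge; C10 methyl and the (Z)-alkenyl arm on C4 on the face away from the C6–C9 bridge; 8,9-acetonide on the C11 side, 7-OTBS on the C4 side | CC(C)(C)[Si](C)(C)O[C@@H]1[C@H]2OC(C)(C)O[C@H]2[C@@]3(C)C(=O)[C@H]([C@@H]3/C(C)=C\CO[Si](C)(C)C(C)(C)C)C1(C)C | intermediate
21 | cyclobutanol from 20 (C11–OH drawn toward the C6–C9 bridge) | CC(C)(C)[Si](C)(C)O[C@@H]1[C@H]2OC(C)(C)O[C@H]2[C@@]3(C)[C@@H](O)[C@H]([C@@H]3/C(C)=C\CO[Si](C)(C)C(C)(C)C)C1(C)C | intermediate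
22 | O-cyclobutyl S-methyl xanthate of 21 | CC(C)(C)[Si](C)(C)O[C@@H]1[C@H]2OC(C)(C)O[C@H]2[C@@]3(C)[C@@H](OC(=S)SC)[C@H]([C@@H]3/C(C)=C\CO[Si](C)(C)C(C)(C)C)C1(C)C | intermediate
23 | xanthate with free (Z)-allylic alcohol at C1 | CC(C)(C)[Si](C)(C)O[C@@H]1[C@H]2OC(C)(C)O[C@H]2[C@@]3(C)[C@@H](OC(=S)SC)[C@H]([C@@H]3/C(C)=C\CO)C1(C)C | intermediate
24 | xanthate with (Z)-enal arm on C4 | CC(C)(C)[Si](C)(C)O[C@@H]1[C@H]2OC(C)(C)O[C@H]2[C@@]3(C)[C@@H](OC(=S)SC)[C@H]([C@@H]3/C(C)=C\C=O)C1(C)C | intermediate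
25 | 7-O-TBS-8,9-O-isopropylidene-longipin-2-en-1-ol (C1 epimers; other centres as in 32) | CC(C)(C)[Si](C)(C)O[C@@H]1[C@H]2OC(C)(C)O[C@H]2[C@@]3(C)[C@@H]4C(O)C=C(C)[C@H]3[C@@H]4C1(C)C | intermediate
26 | 7-O-TBS-8,9-O-isopropylidene-longipin-2-en-1-one (all centres as in 32) | CC(C)(C)[Si](C)(C)O[C@@H]1[C@H]2OC(C)(C)O[C@H]2[C@@]3(C)[C@@H]4C(=O)C=C(C)[C@H]3[C@@H]4C1(C)C | intermediate
27 | (4R,5S,7S,8R,9S,10R,11R)-7,8,9-trihydroxylongipin-2-en-1-one | O[C@@H]1[C@@H](O)[C@@H](O)[C@@]2(C)[C@@H]3C(=O)C=C(C)[C@H]2[C@@H]3C1(C)C | intermediate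
28 | 8-O-acetyl derivative of 27 | O[C@@H]1[C@@H](OC(C)=O)[C@@H](O)[C@@]2(C)[C@@H]3C(=O)C=C(C)[C@H]2[C@@H]3C1(C)C | intermediate
29 | angelic acid, (Z)-2-methylbut-2-enoic acid | C/C=C(/C)C(=O)O | starting material
30 | angelic 2,4,6-trichlorobenzoic anhydride | C/C=C(/C)C(=O)OC(=O)c1c(Cl)cc(Cl)cc1Cl | intermediate
31 | 8-acetoxy-7-angeloyloxy-9-hydroxylongipin-2-en-1-one (7-O-angeloyl mono-ester of 28) | C/C=C(/C)C(=O)O[C@@H]1[C@@H](OC(C)=O)[C@@H](O)[C@@]2(C)[C@@H]3C(=O)C=C(C)[C@H]2[C@@H]3C1(C)C | intermediate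
32 | (4R,5S,7S,8R,9S,10R,11R)-8-acetoxy-7,9-bis(angeloyloxy)longipin-2-en-1-one | C/C=C(/C)C(=O)O[C@@H]1[C@@H](OC(C)=O)[C@@H](OC(=O)/C(C)=C\C)[C@@]2(C)[C@@H]3C(=O)C=C(C)[C@H]2[C@@H]3C1(C)C | target

Total step count: 20. Longest linear sequence: 18 steps (steps 3–20).

**Steps most likely to fail**

Step 11. The seven-membered bridged closure is slow, so ketene oligomerisation, closure in the fused mode (C11 to C4, six-membered ring) or attack on the wrong diene face relative to C9 may take over. Fallback: acid 17 is condensed with pyrrolidine to N-acylpyrrolidine F1. Triflic anhydride and 2,4,6-collidine in 1,2-dichloroethane convert it into keteniminium triflate F2, a far stronger electrophile that should close onto the diene terminus at lower temperature and give cyclobutaniminium triflate F3. Aqueous NaHCO3 hydrolysis returns to cyclobutanone 20.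

Step 16. The cyclobutyl radical may be reduced by tin hydride before it closes, the addition to the formyl group is reversible, and tin radicals may add to the enal oxygen and scramble the Z geometry. Fallback with reversed roles (C1 as an acyl radical, C11 as a radical acceptor that fragments irreversibly): ketone 20 is condensed with 1-amino-2-phenylaziridine to N-aziridinylimine F4. HF·pyridine gives allylic alcohol F5, MnO2 gives enal F6, NaClO2/NaH2PO4/2-methylbut-2-ene gives acid F7, and PhSeSePh/Bu3P gives Se-phenyl selenoester F8. Bu3SnH/AIBN then generates the Z-enoyl radical, which adds 6-exo to C11 of the C=N bond; loss of styrene and N2 leaves the C11 radical, which takes hydrogen on the face toward the C6–C9 bridge. This comes back to the route at enone 26 and bypasses steps 12–17.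

Step 20. Forcing conditions at the two neopentyl-type hydroxyls may let the acetyl group migrate from O8 to the cis O9 before angeloylation, the second acylation may stall at the mono-ester, and the angelate may isomerise. Fallback that introduces the acetate last: triol 27 is silylated at the least hindered hydroxyl with TESCl/imidazole to 8-O-triethylsilyl triol F9. Double angeloylation as in step 20 gives 7,9-di-O-angeloyl-8-O-triethylsilyl ether F10, and HF·pyridine gives 7,9-di-O-angeloyl-8-ol F11. Acetylation with Ac2O and catalytic Sc(OTf)3 (no base) comes back to the route at target 32.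

**Further compounds**
F1 | step 11 | N-acylpyrrolidine of acid 17 | O=C(N1CCCC1)CC(C)(C)[C@H](O[Si](C)(C)C(C)(C)C)[C@H]1OC(C)(C)O[C@H]1/C(C)=C/C(C)=C\CO[Si](C)(C)C(C)(C)C
F2 | step 11 | keteniminium triflate from F1 | C(=C=[N+]1CCCC1)C(C)(C)[C@H](O[Si](C)(C)C(C)(C)C)[C@H]1OC(C)(C)O[C@H]1/C(C)=C/C(C)=C\CO[Si](C)(C)C(C)(C)C.[O-]S(=O)(=O)C(F)(F)F
F3 | step 11 | cyclobutaniminium triflate (pyrrolidinium analogue of 20) | CC(C)(C)[Si](C)(C)O[C@@H]1[C@H]2OC(C)(C)O[C@H]2[C@@]3(C)C(=[N+]4CCCC4)[C@H]([C@@H]3/C(C)=C\CO[Si](C)(C)C(C)(C)C)C1(C)C.[O-]S(=O)(=O)C(F)(F)F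
F4 | step 16 | N-(2-phenylaziridin-1-yl)imine of 20 | CC(C)(C)[Si](C)(C)O[C@@H]1[C@H]2OC(C)(C)O[C@H]2[C@@]3(C)C(=NN4CC4c4ccccc4)[C@H]([C@@H]3/C(C)=C\CO[Si](C)(C)C(C)(C)C)C1(C)C
F5 | step 16 | aziridinylimine with free (Z)-allylic alcohol | CC(C)(C)[Si](C)(C)O[C@@H]1[C@H]2OC(C)(C)O[C@H]2[C@@]3(C)C(=NN4CC4c4ccccc4)[C@H]([C@@H]3/C(C)=C\CO)C1(C)C
F6 | step 16 | aziridinylimine (Z)-enal | CC(C)(C)[Si](C)(C)O[C@@H]1[C@H]2OC(C)(C)O[C@H]2[C@@]3(C)C(=NN4CC4c4ccccc4)[C@H]([C@@H]3/C(C)=C\C=O)C1(C)C
F7 | step 16 | aziridinylimine (Z)-enoic acid | CC(C)(C)[Si](C)(C)O[C@@H]1[C@H]2OC(C)(C)O[C@H]2[C@@]3(C)C(=NN4CC4c4ccccc4)[C@H]([C@@H]3/C(C)=C\C(=O)O)C1(C)C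
F8 | step 16 | aziridinylimine Se-phenyl (Z)-selenoester | CC(C)(C)[Si](C)(C)O[C@@H]1[C@H]2OC(C)(C)O[C@H]2[C@@]3(C)C(=NN4CC4c4ccccc4)[C@H]([C@@H]3/C(C)=C\C(=O)[Se]c5ccccc5)C1(C)C
F9 | step 20 | 8-O-triethylsilyl derivative of triol 27 | O[C@@H]1[C@@H](O[Si](CC)(CC)CC)[C@@H](O)[C@@]2(C)[C@@H]3C(=O)C=C(C)[C@H]2[C@@H]3C1(C)C
F10 | step 20 | 7,9-di-O-angeloyl-8-O-triethylsilyl derivative | C/C=C(/C)C(=O)O[C@@H]1[C@@H](O[Si](CC)(CC)CC)[C@@H](OC(=O)/C(C)=C\C)[C@@]2(C)[C@@H]3C(=O)C=C(C)[C@H]2[C@@H]3C1(C)C
F11 | step 20 | 7,9-di-O-angeloyl-8-hydroxylongipin-2-en-1-one | C/C=C(/C)C(=O)O[C@@H]1[C@@H](O)[C@@H](OC(=O)/C(C)=C\C)[C@@]2(C)[C@@H]3C(=O)C=C(C)[C@H]2[C@@H]3C1(C)C
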